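**Retrosynthetic overview**

1. Target 12 ⇒ butenolide 10 plus a carboxyl group delivered as the formate-derived CO2 radical anion. This polarity-reversed carboxyl adds to the electrophilic β-carbon C4, so two normally electrophilic carbons are joined, and the step sets C4 and C3.
2. Butenolide 10 ⇒ α-methylene lactone 9 by moving the exocyclic alkene into the ring.
3. Lactone 9 ⇒ 16-hydroxyhexadecan-2-one 4 plus the 2-(methoxycarbonyl)allyl carbonate 6, by enantioselective C-allylation at the carbinol carbon (sets C5) and lactonisation.
4. Hydroxy ketone 4 ⇒ ω-pentadecalactone 1 plus a one-carbon nucleophile.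
5. Ring order: the γ-lactone is the only ring. It is closed in step 3 and kept to the end. No protecting groups are used.

Assumption: the (R)-configured iridium catalyst is taken to allylate the Re face of aldehyde 7, giving 5S, by analogy with other unbranched aliphatic alcohols; the antipodal ligand is equally available.

Lactone positions below use furanone numbering: C3 carries the methyl, C4 the carboxyl, C5 the chain. In the acid name these are C4, C3 and C2.

**Route**

Step 1
Reactants: 1 oxacyclohexadecan-2-one (ω-pentadecalactone)
Product: 4 16-hydroxyhexadecan-2-one, via dilithium enolate alkoxide 2 (not isolated), via silyl ketone 3 (not isolated)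
Conditions: Me3SiCH2Li (2.3 equiv), THF/pentane, 0 °C → rt; MeOH, rt; 1 M HCl work-up
Reagents that add atoms: (trimethylsilyl)methyllithium, [Li]C[Si](C)(C)C
Why: Ester-to-methyl-ketone conversion with (trimethylsilyl)methyllithium: after ring-opening addition, the second equivalent deprotonates the α-silyl ketone to enolate 2, which blocks over-addition, and methanol then protonates it and cleaves the labile C–Si bond to leave the methyl ketone.

Step 2
Reactants: 5 methyl 2-(hydroxymethyl)prop-2-enoate
Product: 6 methyl 2-{[(tert-butoxycarbonyl)oxy]methyl}prop-2-enoate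
Conditions: Boc2O (1.1 equiv), DMAP (5 mol %), CH2Cl2, 0 °C → rt
Reagents that add atoms: di-tert-butyl dicarbonate, CC(C)(C)OC(=O)OC(=O)OC(C)(C)C
Why: DMAP-catalysed O-acylation of the primary allylic alcohol gives the allylic tert-butyl carbonate used as the allyl donor.

Step 3
Reactants: 4 16-hydroxyhexadecan-2-one; 6 methyl 2-{[(tert-butoxycarbonyl)oxy]methyl}prop-2-enoate (2 equiv)
Product: 9 (5S)-3-methylidene-5-(14-oxopentadecyl)oxolan-2-one, via 15-oxohexadecanal 7 (not isolated), via hydroxy ester 8 (not isolated)
Conditions: [Ir(cod)Cl]2 (2.5 mol %), (R)-SEGPHOS (5 mol %), 4-cyano-3-nitrobenzoic acid (10 mol %), Cs2CO3 (20 mol %), THF, 70 °C; then TsOH·H2O (10 mol %), CH2Cl2, rt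
Reagents that add atoms: none
Why: Krische-type iridium-catalysed transfer-hydrogenative 2-(alkoxycarbonyl)allylation: the primary alcohol is dehydrogenated to aldehyde 7, the chiral π-allyliridium C,O-benzoate adds to its Re face through a closed chair transition state to set C5 as S, the dialkyl ketone is inert to this allyl species, and hydroxy ester 8 lactonises.

Step 4
Reactants: 9 (5S)-3-methylidene-5-(14-oxopentadecyl)oxolan-2-one
Product: 10 (5S)-3-methyl-5-(14-oxopentadecyl)furan-2(5H)-one
Conditions: RhCl3·3H2O (5 mol %), EtOH, 80 °C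
Reagents that add atoms: none
Why: Metal-hydride olefin isomerisation: a rhodium hydride formed from ethanol adds to the exocyclic CH2 and β-hydride elimination from C4 gives the more stable conjugated trisubstituted butenolide, and because rhodium sits at C3 and never at C4 the C5–H bond is untouched and the S centre is kept.

Step 5
Reactants: 10 (5S)-3-methyl-5-(14-oxopentadecyl)furan-2(5H)-one
Product: 12 (2S,3R,4S)-4-methyl-5-oxo-2-(14-oxopentadecyl)oxolane-3-carboxylic acid, via potassium carboxylate 11 (not isolated)
Conditions: HCO2K (5 equiv), 4CzIPN (2 mol %), methyl thioglycolate (20 mol %), DMSO, 450 nm LEDs, 25 °C; then 1 M HCl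
Reagents that add atoms: potassium formate, [K+].[O-]C=O
Why: Proposed new method: a thiyl radical abstracts hydrogen from formate to give the CO2 radical anion, a nucleophilic carboxyl species of reversed polarity, which adds to the electrophilic C4 of the butenolide anti to the C5 chain (sets C4, trans to the chain); the planar C3 radical (or the enolate formed from it by reduction) then takes hydrogen on the face opposite the new carboxylate (sets C3, methyl cis to CO2H), while the dialkyl ketone lies beyond the reducing power of the radical anion; the closest known reaction type is the thiol/photocatalyst Giese-type hydrocarboxylation of acrylates and related Michael acceptors with formate salts, combined with the known trans selectivity of radical additions to 5-substituted furan-2(5H)-ones.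

**Compound list**

1 | oxacyclohexadecan-2-one (ω-pentadecalactone) | O=C1CCCCCCCCCCCCCCO1 | starting material
2 | dilithium 16-oxido-1-(trimethylsilyl)hexadec-1-en-2-olate | [Li+].[Li+].C[Si](C)(C)C=C([O-])CCCCCCCCCCCCCC[O-] | intermediate (not isolated)
3 | 16-hydroxy-1-(trimethylsilyl)hexadecan-2-one | C[Si](C)(C)CC(=O)CCCCCCCCCCCCCCO | intermediate (not isolated)
4 | 16-hydroxyhexadecan-2-one | CC(=O)CCCCCCCCCCCCCCO | intermediate
5 | methyl 2-(hydroxymethyl)prop-2-enoate | C=C(CO)C(=O)OC | starting material
6 | methyl 2-{[(tert-butoxycarbonyl)oxy]methyl}prop-2-enoate | C=C(COC(=O)OC(C)(C)C)C(=O)OC | intermediate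
7 | 15-oxohexadecanal | CC(=O)CCCCCCCCCCCCCC=O | intermediate (not isolated)
8 | methyl (4S)-4-hydroxy-2-methylidene-18-oxononadecanoate | CC(=O)CCCCCCCCCCCCC[C@H](O)CC(=C)C(=O)OC | intermediate (not isolated)
9 | (5S)-3-methylidene-5-(14-oxopentadecyl)oxolan-2-one | CC(=O)CCCCCCCCCCCCC[C@@H]1OC(=O)C(=C)C1 | intermediate
10 | (5S)-3-methyl-5-(14-oxopentadecyl)furan-2(5H)-one | CC(=O)CCCCCCCCCCCCC[C@@H]1OC(=O)C(C)=C1 | intermediate
11 | potassium (2S,3R,4S)-4-methyl-5-oxo-2-(14-oxopentadecyl)oxolane-3-carboxylate | CC(=O)CCCCCCCCCCCCC[C@@H]1OC(=O)[C@@H](C)[C@H]1C(=O)[O-].[K+] | intermediate (not isolated)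
12 | (2S,3R,4S)-4-methyl-5-oxo-2-(14-oxopentadecyl)oxolane-3-carboxylic acid (chain trans to CO2H, CO2H cis to methyl) | CC(=O)CCCCCCCCCCCCC[C@@H]1OC(=O)[C@@H](C)[C@H]1C(=O)O | target

**Step count**

Total: 5 steps. Longest linear sequence: 4 steps (1 → 4 → 9 → 10 → 12); step 2 is a one-step reagent preparation.

**Steps most likely to fail, with fallbacks**

Step 5 is the largest risk. The trisubstituted butenolide may accept the radical anion slowly. Electron transfer to the butenolide may compete with addition. The hydrogen delivery at C3 may give some of the 3-epimer, which would have to be removed by crystallisation of the acid. The fallback replaces the radical by an ionic carboxyl-anion equivalent. It sets out from 10: ethylene glycol and PPTS in refluxing benzene give the ketal (5S)-3-methyl-5-[13-(2-methyl-1,3-dioxolan-2-yl)tridecyl]furan-2(5H)-one F1. Tris(methylthio)methyllithium (from HC(SMe)3 and n-BuLi, THF, −78 °C) adds to C4 anti to the chain to give the lithium enolate F2. Quenching at −78 °C with AcOH protonates C3 anti to the bulky new group and gives (3S,4R,5S)-3-methyl-5-[13-(2-methyl-1,3-dioxolan-2-yl)tridecyl]-4-[tris(methylsulfanyl)methyl]oxolan-2-one F3. HgO and BF3·OEt2 in aqueous THF then unveil both the carboxylic acid and the ketone, and the route is rejoined at 12.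

Step 3 is the second risk. The ketone may be partly reduced by transfer hydrogenation, the alcohol may add to the acrylate in oxa-Michael fashion, and the enantioselectivity or face sense may be worse than assumed for this unbranched substrate. The fallback changes from alcohol-level transfer hydrogenation to a reductive allylation of the isolated aldehyde. It sets out from 4: TEMPO (10 mol %) and PhI(OAc)2 in CH2Cl2 give 15-oxohexadecanal 7, here isolated. A Nozaki–Hiyama–Kishi allylation with ethyl 2-(bromomethyl)acrylate follows, using CrCl2 (10 mol %), a chiral carbazole-bis(oxazoline) ligand chosen for Re-face attack, Mn powder and Cp2ZrCl2 in THF. It gives ethyl (4S)-4-hydroxy-2-methylidene-18-oxononadecanoate F4, which lactonises with TsOH·H2O and rejoins the route at 9.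

Step 4 is the third risk. The migration may stop short, the ketone may be partly ketalised, and any over-migration to the enol lactone would erode the C5 configuration. The fallback removes the exocyclic carbon and puts a methyl group back by cross-coupling. It sets out from 9: ozonolysis (O3, CH2Cl2, −78 °C; Me2S) gives the α-keto lactone as its enol, (5S)-3-hydroxy-5-(14-oxopentadecyl)furan-2(5H)-one F5. PhNTf2 and Et3N in CH2Cl2 give (5S)-2-oxo-5-(14-oxopentadecyl)-2,5-dihydrofuran-3-yl trifluoromethanesulfonate F6. Stille methylation (Me4Sn, Pd(PPh3)4, LiCl, THF, 65 °C) under neutral conditions then rejoins the route at 10.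

**Further compounds**

F1 | step 5 | (5S)-3-methyl-5-[13-(2-methyl-1,3-dioxolan-2-yl)tridecyl]furan-2(5H)-one | CC1(CCCCCCCCCCCCC[C@@H]2OC(=O)C(C)=C2)OCCO1
F2 | step 5 | lithium (4R,5S)-3-methyl-5-[13-(2-methyl-1,3-dioxolan-2-yl)tridecyl]-4-[tris(methylsulfanyl)methyl]-4,5-dihydrofuran-2-olate | [Li+].CC1(CCCCCCCCCCCCC[C@@H]2OC([O-])=C(C)[C@H]2C(SC)(SC)SC)OCCO1
F3 | step 5 | (3S,4R,5S)-3-methyl-5-[13-(2-methyl-1,3-dioxolan-2-yl)tridecyl]-4-[tris(methylsulfanyl)methyl]oxolan-2-one | CC1(CCCCCCCCCCCCC[C@@H]2OC(=O)[C@@H](C)[C@H]2C(SC)(SC)SC)OCCO1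
F4 | step 3 | ethyl (4S)-4-hydroxy-2-methylidene-18-oxononadecanoate | CC(=O)CCCCCCCCCCCCC[C@H](O)CC(=C)C(=O)OCC
F5 | step 4 | (5S)-3-hydroxy-5-(14-oxopentadecyl)furan-2(5H)-one | CC(=O)CCCCCCCCCCCCC[C@@H]1OC(=O)C(O)=C1
F6 | step 4 | (5S)-2-oxo-5-(14-oxopentadecyl)-2,5-dihydrofuran-3-yl trifluoromethanesulfonate | CC(=O)CCCCCCCCCCCCC[C@@H]1OC(=O)C(OS(=O)(=O)C(F)(F)F)=C1
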